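**Retrosynthetic overview**

- Ring letters: A = benzo ring of the chromanone, C = pyranone, B = aryl ring at C2, D = dimethylpyran fused to B. The last skeletal bond is C2(ring C)–C6(ring B), made with control of the 2S centre by rhodium-catalysed 1,4-addition of a (2,2-dimethylchroman-6-yl)boronic acid to a 7-silyloxy-8-prenylchromone.
- Rings A and C are bought as 7-hydroxychromone; the prenyl group is placed at C8 by Claisen rearrangement of the 7-O-(1,1-dimethylallyl) ether.
- Ring D is built first, onto ring B, by a one-flask [3+3] annulation of a 2-fluorobenzyl unit (nucleophilic benzylic C4, electrophilic C8a–F) with 2,2-dimethyloxirane (electrophilic CH2 = C3, latent alkoxide = O1).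
- Enabling feature: in ring D the benzylic C4 and the ether carbon C8a are ortho neighbours on ring B, and C2 is a quaternary carbon, so the oxirane opens only at CH2 and the tertiary alkoxide cannot eliminate. C6, para to C8a, carries a chlorine that activates the C8a–F substitution and later becomes the boron handle.

Key step: step 1

Remark: compounds 1, 8 and 9 are taken as catalogue compounds (9 is otherwise one step from 2-methylbut-3-en-2-ol and Boc2O), and the ligand antipode named in step 6 is the one expected to give 2S, a sense of induction that should be confirmed on a small scale.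

**Route**

Step 1
Reactants: 1 2-(bromomethyl)-4-chloro-1-fluorobenzene (5-chloro-2-fluorobenzyl bromide); 2 2,2-dimethyloxirane
Product: 6 6-chloro-2,2-dimethyl-3,4-dihydro-2H-chromene, via Grignard reagent 3 (not isolated), via bromomagnesium alkoxide 4 (not isolated), via potassium alkoxide 5 (not isolated)
Conditions: Mg turnings, 2-MeTHF, 0 °C; then 2, CuI (5 mol%), −30 → 0 °C; then KOt-Bu (1.5 equiv), DMPU, 90 °C (ether solvent distilled off); H2O work-up
Reagents that add atoms: magnesium, [Mg] (ends in 3 and 4 only); potassium tert-butoxide, CC(C)(C)[O-].[K+] (its potassium ends in 5 only); no reagent atom remains in 6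
Why: Magnesium insertion into the benzylic C–Br bond of 1 gives Grignard reagent 3, whose CuI-catalysed SN2 attack on the unsubstituted CH2 of oxirane 2 forms the benzylic CH2–CH2 bond and unveils the tertiary alkoxide 4; metathesis with KOt-Bu gives potassium alkoxide 5, which adds to the fluorine-bearing ring carbon ortho to the chain and expels fluoride (addition–elimination through a Meisenheimer anion) to form the aryl–O bond. The closest known reaction types are the copper-catalysed opening of 2,2-disubstituted oxiranes by benzylic Grignard reagents and the intramolecular SNAr etherification of 2-fluorophenyl alkanols to chromans, here run in one flask as a formal [3+3] annulation. Ring D closes by six-membered ipso attack of O on the arene carbon (6-exo-trig with respect to the C8a–C8 π bond that takes up the charge), the only ring size the four-atom tether allows. No stereocentre is formed. The step needs opening of 2 at CH2 only (secured by the fully substituted other carbon and by copper catalysis at low temperature, which should outrun magnesium-halide-induced isomerisation of the oxirane), substitution of F and not Cl (F is the better nucleofuge in an addition-limited SNAr and the only halogen within reach of the tether), and acceleration of the ring closure, which the para chlorine should provide by stabilising the Meisenheimer anion while staying inert to the benzylic Grignard reagent.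

Step 2
Reactants: 6 6-chloro-2,2-dimethyl-3,4-dihydro-2H-chromene
Product: 7 (2,2-dimethyl-3,4-dihydro-2H-chromen-6-yl)boronic acid
Conditions: B2(OH)4 (2 equiv), PdCl(XPhos)(2'-aminobiphenyl-2-yl) (second-generation XPhos palladacycle, 2 mol%), XPhos (4 mol%), KOAc (3 equiv), EtOH, 80 °C; aqueous work-up
Reagents that add atoms: tetrahydroxydiboron, OB(O)B(O)O
Why: Miyaura-type palladium-catalysed borylation of an aryl chloride, in which the bulky electron-rich biarylphosphine lets zerovalent palladium insert into the electron-rich C–Cl bond and acetate-assisted transmetalation with the diboron followed by reductive elimination gives the boronic acid directly, with nothing else in 6 reactive under these conditions.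

Step 3
Reactants: 8 7-hydroxy-4H-chromen-4-one; 9 tert-butyl 2-methylbut-3-en-2-yl carbonate
Product: 10 7-[(2-methylbut-3-en-2-yl)oxy]-4H-chromen-4-one
Conditions: Pd(PPh3)4 (3 mol%), THF, 0 °C
Reagents that add atoms: none
Why: Tsuji–Trost O-allylation, in which zerovalent palladium ionises the tertiary allylic carbonate with loss of CO2 and tert-butoxide, the acidic 7-hydroxyl is deprotonated, and the phenoxide attacks the 1,1-dimethylallyl palladium cation at its more substituted terminus under kinetic control at low temperature, which should give the tertiary ether needed for step 4.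

Step 4
Reactants: 10 7-[(2-methylbut-3-en-2-yl)oxy]-4H-chromen-4-one
Product: 12 7-hydroxy-8-(3-methylbut-2-en-1-yl)-4H-chromen-4-one, via ortho-dienone 11 (not isolated)
Conditions: PhNEt2, 150 °C, sealed tube
Reagents that add atoms: none
Why: Aromatic Claisen rearrangement, in which the [3,3] shift delivers the CH2 terminus of the allyl unit to C8 (the ortho position joined to C7 by the bond of higher π order in the benzopyranone), so that the tertiary ether becomes a normal prenyl group and tautomerisation of dienone 11 restores ring A and the free 7-hydroxyl.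

Step 5
Reactants: 12 7-hydroxy-8-(3-methylbut-2-en-1-yl)-4H-chromen-4-one
Product: 13 8-(3-methylbut-2-en-1-yl)-7-{[tri(propan-2-yl)silyl]oxy}-4H-chromen-4-one
Conditions: i-Pr3SiCl, imidazole, DMF, rt
Reagents that add atoms: chlorotri(propan-2-yl)silane, CC(C)[Si](Cl)(C(C)C)C(C)C
Why: Standard silylation of a phenol, which masks the acidic 7-OH that would otherwise turn the chromone into an unreactive phenoxide and protonate the aryl–rhodium species in step 6, with a bulky silyl ether that should withstand the neutral aqueous conditions of that step.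

Step 6
Reactants: 13 8-(3-methylbut-2-en-1-yl)-7-{[tri(propan-2-yl)silyl]oxy}-4H-chromen-4-one; 7 (2,2-dimethyl-3,4-dihydro-2H-chromen-6-yl)boronic acid
Product: 14 (2S)-2-(2,2-dimethyl-3,4-dihydro-2H-chromen-6-yl)-8-(3-methylbut-2-en-1-yl)-7-{[tri(propan-2-yl)silyl]oxy}-2,3-dihydro-4H-chromen-4-one
Conditions: [Rh(OH)(cod)]2 (3 mol%), (S)-MeO-F12-BIPHEP [(S)-6,6'-dimethoxy-2,2'-bis(bis(3,4,5-trifluorophenyl)phosphino)-1,1'-biphenyl] (6.6 mol%), 7 (2.5 equiv), toluene/H2O (10:1), 40 °C
Reagents that add atoms: none
Why: Hayashi–Miyaura asymmetric 1,4-addition, in which the aryl species of monovalent rhodium formed by transmetalation inserts the chromone C2=C3 bond with the aryl group delivered to the Re face of C2 under control of the C2-symmetric bisphosphine (this sets the 2S centre), water cleaves the rhodium enolate, and the electron-poor ligand is of the type known to overcome the low electrophilicity of chromones and to suppress 1,2-addition.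

Step 7
Reactants: 14 (2S)-2-(2,2-dimethyl-3,4-dihydro-2H-chromen-6-yl)-8-(3-methylbut-2-en-1-yl)-7-{[tri(propan-2-yl)silyl]oxy}-2,3-dihydro-4H-chromen-4-one
Product: 15 Euchrenone a17, (2S)-2-(2,2-dimethyl-3,4-dihydro-2H-chromen-6-yl)-7-hydroxy-8-(3-methylbut-2-en-1-yl)-2,3-dihydro-4H-chromen-4-one
Conditions: Bu4NF/AcOH (1:1), THF, 0 °C
Reagents that add atoms: none
Why: Fluoride-induced cleavage of the aryl silyl ether under acetic acid buffering, which should keep the medium too weakly basic for the retro-oxa-Michael ring opening that would racemise C2 and too weakly acidic for cyclisation of the prenyl group onto the liberated 7-OH.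

**Compound list**

1 | 2-(bromomethyl)-4-chloro-1-fluorobenzene (5-chloro-2-fluorobenzyl bromide) | Fc1ccc(Cl)cc1CBr | starting material
2 | 2,2-dimethyloxirane | CC1(C)CO1 | starting material
3 | (5-chloro-2-fluorobenzyl)magnesium bromide | Fc1ccc(Cl)cc1C[Mg]Br | intermediate
4 | bromomagnesium 4-(5-chloro-2-fluorophenyl)-2-methylbutan-2-olate | CC(C)(CCc1cc(Cl)ccc1F)O[Mg]Br | intermediate
5 | potassium 4-(5-chloro-2-fluorophenyl)-2-methylbutan-2-olate | CC(C)(CCc1cc(Cl)ccc1F)[O-].[K+] | intermediate
6 | 6-chloro-2,2-dimethyl-3,4-dihydro-2H-chromene | CC1(C)CCc2cc(Cl)ccc2O1 | intermediate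
7 | (2,2-dimethyl-3,4-dihydro-2H-chromen-6-yl)boronic acid | CC1(C)CCc2cc(B(O)O)ccc2O1 | intermediate
8 | 7-hydroxy-4H-chromen-4-one | O=c1ccoc2cc(O)ccc12 | starting material
9 | tert-butyl 2-methylbut-3-en-2-yl carbonate | CC(C)(C)OC(=O)OC(C)(C)C=C | starting material
10 | 7-[(2-methylbut-3-en-2-yl)oxy]-4H-chromen-4-one | C=CC(C)(C)Oc1ccc2c(c1)occc2=O | intermediate
11 | 8-(3-methylbut-2-en-1-yl)-8H-chromene-4,7-dione (ortho-dienone, racemic at C8) | CC(C)=CCC1C(=O)C=CC2=C1OC=CC2=O | intermediate
12 | 7-hydroxy-8-(3-methylbut-2-en-1-yl)-4H-chromen-4-one | CC(C)=CCc1c(O)ccc2c1occc2=O | intermediate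
13 | 8-(3-methylbut-2-en-1-yl)-7-{[tri(propan-2-yl)silyl]oxy}-4H-chromen-4-one | CC(C)=CCc1c(O[Si](C(C)C)(C(C)C)C(C)C)ccc2c1occc2=O | intermediate
14 | (2S)-2-(2,2-dimethyl-3,4-dihydro-2H-chromen-6-yl)-8-(3-methylbut-2-en-1-yl)-7-{[tri(propan-2-yl)silyl]oxy}-2,3-dihydro-4H-chromen-4-one | CC(C)=CCc1c(O[Si](C(C)C)(C(C)C)C(C)C)ccc2c1O[C@H](c1ccc3c(c1)CCC(C)(C)O3)CC2=O | intermediate
15 | Euchrenone a17, (2S)-2-(2,2-dimethyl-3,4-dihydro-2H-chromen-6-yl)-7-hydroxy-8-(3-methylbut-2-en-1-yl)-2,3-dihydro-4H-chromen-4-one | CC(C)=CCc1c(O)ccc2c1O[C@H](c1ccc3c(c1)CCC(C)(C)O3)CC2=O | target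

**Step count and risks**

Total steps: 7. Longest linear sequence: 5 (steps 3, 4, 5, 6, 7).

Steps most likely to fail:

Step 1. Three processes may erode it: Wurtz-type homocoupling during magnesium insertion, halide-induced isomerisation of the oxirane before ring opening, and slow ipso attack of the hindered tertiary alkoxide while it is held in magnesium aggregates (with elimination–addition at the C–Cl site as a competing path at high temperature). The fallback sets out from oxirane 2 and returns at 6, and closes ring D by cross-coupling instead of SNAr. Magnesium insertion into purchased 1-bromo-2-(bromomethyl)-4-chlorobenzene (Brc1ccc(Cl)cc1CBr) would give (2-bromo-5-chlorobenzyl)magnesium bromide F1. Its CuI-catalysed addition to 2 at −30 °C and aqueous work-up would give the isolated alcohol 4-(2-bromo-5-chlorophenyl)-2-methylbutan-2-ol F2. A Buchwald–Hartwig etherification (Pd(OAc)2, 2-(di-tert-butylphosphino)-1,1'-binaphthyl, Cs2CO3, toluene, 80 °C) would then close F2 to 6; zerovalent palladium should insert into C–Br in preference to C–Cl, and the tethered tertiary alkoxide should undergo C–O reductive elimination.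

Step 6. The electron-rich 7-silyloxychromone may turn over slowly, the electron-rich boronic acid may protodeboronate, and facial discrimination may be insufficient. The fallback sets out from 13 and 7 and returns at 14, and replaces asymmetric induction by kinetic resolution. A conjugate addition under divalent palladium catalysis with an achiral ligand (Pd(OCOCF3)2, 2,2'-bipyridine, ClCH2CH2Cl/H2O, 60 °C) would give racemic 2-(2,2-dimethyl-3,4-dihydro-2H-chromen-6-yl)-8-(3-methylbut-2-en-1-yl)-7-{[tri(propan-2-yl)silyl]oxy}-2,3-dihydro-4H-chromen-4-one F3. Asymmetric transfer hydrogenation (RuCl(p-cymene)(TsDPEN), HCO2H/Et3N, with the TsDPEN antipode that reduces the 2R ketone faster) should convert the unwanted enantiomer into the cis alcohol (2R,4R)-2-(2,2-dimethyl-3,4-dihydro-2H-chromen-6-yl)-8-(3-methylbut-2-en-1-yl)-7-{[tri(propan-2-yl)silyl]oxy}-3,4-dihydro-2H-chromen-4-ol F4. Unreduced 14 would then be separated by chromatography.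

Step 4. The tertiary allyl ether may lose isoprene thermally before it rearranges, and part of the material may migrate to C6. The fallback sets out from 8 and returns at 13; it bypasses 10 to 12 and places the prenyl group by cross-coupling. Iodination ortho to the hydroxyl (N-iodosuccinimide, DMF, rt) would give 7-hydroxy-8-iodo-4H-chromen-4-one F5. Silylation (i-Pr3SiCl, imidazole, DMF) would give 8-iodo-7-{[tri(propan-2-yl)silyl]oxy}-4H-chromen-4-one F6. A linear-selective Negishi coupling (Pd(OAc)2, CPhos, THF, rt) with (3-methylbut-2-en-1-yl)zinc bromide F7, made in the flask from prenyl bromide, zinc dust and LiCl, would then give 13.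

**Further compounds**

F1 | step 1 | (2-bromo-5-chlorobenzyl)magnesium bromide | Brc1ccc(Cl)cc1C[Mg]Br
F2 | step 1 | 4-(2-bromo-5-chlorophenyl)-2-methylbutan-2-ol | CC(C)(O)CCc1cc(Cl)ccc1Br
F3 | step 6 | racemic 2-(2,2-dimethyl-3,4-dihydro-2H-chromen-6-yl)-8-(3-methylbut-2-en-1-yl)-7-{[tri(propan-2-yl)silyl]oxy}-2,3-dihydro-4H-chromen-4-one | CC(C)=CCc1c(O[Si](C(C)C)(C(C)C)C(C)C)ccc2c1OC(c1ccc3c(c1)CCC(C)(C)O3)CC2=O
F4 | step 6 | (2R,4R)-2-(2,2-dimethyl-3,4-dihydro-2H-chromen-6-yl)-8-(3-methylbut-2-en-1-yl)-7-{[tri(propan-2-yl)silyl]oxy}-3,4-dihydro-2H-chromen-4-ol | CC(C)=CCc1c(O[Si](C(C)C)(C(C)C)C(C)C)ccc2c1O[C@@H](c1ccc3c(c1)CCC(C)(C)O3)C[C@H]2O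
F5 | step 4 | 7-hydroxy-8-iodo-4H-chromen-4-one | O=c1ccoc2c(I)c(O)ccc12
F6 | step 4 | 8-iodo-7-{[tri(propan-2-yl)silyl]oxy}-4H-chromen-4-one | O=c1ccoc2c(I)c(O[Si](C(C)C)(C(C)C)C(C)C)ccc12
F7 | step 4 | (3-methylbut-2-en-1-yl)zinc bromide | CC(C)=CC[Zn]Br
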